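## The problem

The target 21 is a 2,3-trans 3-O-methyl dihydroflavonol: a chroman-4-one with methoxy groups on C5, C6 and C7 of ring A, the aryl group on C2 and a methoxy group on C3 of ring C, and a 4-methoxyhydroquinone as ring B. It has two adjacent stereocentres, C2 (R) and C3 (R). The trans arrangement is the more stable one, so C3, which is alpha to the C4 carbonyl, can follow C2, whereas C2 has to be set by a reagent. Both centres are fragile: the C2–O1 bond is benzylic to a ring with ortho and para oxygen and ionizes in acid, and deprotonation at C3 can expel O1 by beta-elimination to an achiral enone, which erases both centres. The hydroquinone of ring B is oxidized by air once free and must stay masked to the end; the C5 oxygen is peri to the carbonyl, where a free phenol is chelated and a methyl ether is cleaved by Lewis acids. Ring A has oxygen on C5, C7 and C8a in the alternating pattern of a phloroglucinol, with one more oxygen on C6, which is the pattern of a folded poly-beta-keto chain. Because the C8a oxygen is the ring oxygen O1, a 2,3-dihydro-4H-pyran-4-one that already holds C2, C3, C4, C4a and C8a can carry C8, C7, C6 and C5 as a keto ester chain on C8a. The ester carbon of that chain can reach only C4a, so a Claisen closure of ring A can give nothing but the 5,6,7-pattern. Chromanone numbering is used for every intermediate.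

## Retrosynthesis

**21 to 20 (two benzyl–O bonds of ring B).** The free hydroquinone is made last because it is oxidized by air. Benzyl is preferred to acetal or silyl groups because it should survive TiCl4 at low temperature, strong base, zerovalent palladium, Mg(OMe)2 and Ag2O, and to methyl because it stays distinct from the five methoxy groups. The forward step must remove two aryl benzyl ethers without reducing the aryl ketone or cleaving the C2–O1 bond.

**20 to 19 (O–CH3 bonds at C5 and C7).** These two oxygens are the ester and ketone carbonyls of the chain that closes ring A, so they appear as free phenols. Carrying them as methyl ethers through the ring closure would need enol ethers of defined geometry and was set aside. The precursor 19 is simpler by two methyl groups; the forward step must methylate a chelated phenol without a base strong enough to deprotonate C3.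

**19 to 17 (C4a–C5, via trione 18).** This is the strategic cut. It removes ring A and leaves the dihydropyranone keto ester 17, whose chain can fold only onto C4a. Cuts inside ring C of a finished chromanone (O1–C8a, C4–C4a or O1–C2) would need a fully substituted ring A as an aromatic building block, whereas here every carbon of ring A comes from acetoacetate and malonate. The forward step must acylate C4a with the ester carbon while leaving the C3 proton alone.

**17 to 13 and 15 (C6–C7).** The neighbouring cut, C7–C8, would be the acylation of a C8 carbanion of a 6-methyl dihydropyranone by diester 14. It is set aside because the C–H bond of 14 is far more acidic than the C8 methyl group, so the carbanion would be protonated and not acylated, and because the strong base could also remove the C3 proton. With reversed polarity, C7 is the acyl carbon of acid 13 and C6 is the nucleophilic carbon of half-ester salt 15, and the bond forms under nearly neutral conditions. Salt 15 comes from 14 in one step.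

**13 to 12 to 9 and 10 (O1–C8a and C4–C4a).** The enol ether bond O1–C8a is cut to a hydroxy diketone (11 in the forward sense), and C4–C4a is cut to Weinreb amide 9 and allyl acetoacetate 10, which supplies C4a, C8a, C8 and C7 in the right oxidation states. A cycloaddition of aldehyde 4 with an oxygenated diene would form O1–C2 and C2–C3 at once, but would leave the regiochemistry of diene formation and the configuration at C3 open. The allyl ester is chosen because it is removed without hydroxide or strong acid. The forward steps need a mild cyclodehydration and a neutral ester cleavage.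

**9 to 8 to 7 and 4 (C2–C3).** Cutting the bond between the two stereocentres gives aldehyde 4 and the glycolate imide 7. An auxiliary-controlled anti aldol addition sets both centres in one step with the C3 methoxy group already in place, so no hydroxyl has to be methylated next to a carbonyl later. The forward reaction must be anti-selective and must not expose the electron-rich benzylic alkoxide to warm Lewis acid.

**4 to 2 to 1; 7 to 5 and 6; 15 to 14.** The formyl C–C bond of 4 is cut to the dibenzyl ether 2 of methoxyhydroquinone 1; formylation goes para to the methoxy group. Imide 7 is the N-acyl derivative of auxiliary 5 with methoxyacetyl chloride 6, and 15 is the half-saponification product of 14. All are commercial or one step from commercial material.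

## Roads not taken

**Alternative 1:** The cut is the C3=C4 double bond of a 2H-chromene, preceded by O1–C2.
- Forward: an allylic etherification with [Ir(cod)Cl]2 and a chiral phosphoramidite would set C2 in the bis-allylic ether A1, 1,4-bis(benzyloxy)-2-[(1S)-1-(2-ethenyl-3,4,5-trimethoxyphenoxy)prop-2-en-1-yl]-5-methoxybenzene. RuCl2(=CHPh)(PCy3)(H2IMes), the second-generation Grubbs catalyst, would then close ring C to chromene A2, (S)-2-[2,5-bis(benzyloxy)-4-methoxyphenyl]-5,6,7-trimethoxy-2H-chromene, with loss of ethylene.
- Merits: both reactions are known for this substrate class, so the key step is safer than the one chosen; ring A is bought complete; C2 comes from a catalyst, not an auxiliary.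
- Weak points: A2 has neither the C3 oxygen nor the C4 carbonyl. At least three further operations are needed (oxygenation of the C3=C4 bond trans to the aryl group, oxidation at C4, O-methylation at C3), with C3 controlled by C2 alone. All run on electron-rich 2-aryl chromenes or chromanols, which open at C2–O1 by electrocyclic or acid pathways and would then lose the C2 configuration.
- Comparison: Alternative 1 has the more reliable key step but a longer and more delicate end game. The chosen plan has the C3 methoxy group and the C4 carbonyl in place before ring A exists, and pays for this with an unprecedented ring closure.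

**Alternative 2:** The cut removes O1–C8a and C4–C4a together and leaves an aryne and an aldol ester.
- Forward: CsF would release the aryne from silyl triflate A3, 2,3,4-trimethoxy-6-(trimethylsilyl)phenyl trifluoromethanesulfonate. The C2 alkoxide of A4, methyl (2R,3R)-3-[2,5-bis(benzyloxy)-4-methoxyphenyl]-3-hydroxy-2-methoxypropanoate, would add at C8a, the aryne carbon remote from the methoxy group, and the aryl anion at C4a would attack the ester. The product A5 is the same compound as 20.
- Merits: it is the most convergent and clearly the shortest road. A5 needs only hydrogenolysis, no phenol has to be methylated, and the stereocentres come from the same kind of anti aldol unit as here.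
- Weak points: a hindered secondary alkoxide adds slowly to an aryne, and the aryl anion can be protonated by remaining alcohol before it acylates. The alkoxide of A4 can undergo retro-aldol cleavage or epimerize C3 under fluoride. Regiochemistry rests on polarization by one methoxy group, and A3 needs a multistep, regiocontrolled preparation.
- Comparison: on step count and end game Alternative 2 is better, and it would be preferred if its annulation could be relied on. The chosen plan sets against it that ring C is closed by an ordinary cyclodehydration, that its one uncertain step is intramolecular and driven by aromatization, and that the ring A pattern follows from connectivity.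

**Alternative 3:** The cut is O1–C8a with ring A otherwise complete.
- Forward: PhI(OAc)2 in methanol would oxidize the C7 phenol of A6, (2R,3R)-3-[2,5-bis(benzyloxy)-4-methoxyphenyl]-3-hydroxy-1-(4-hydroxy-2,3-dimethoxyphenyl)-2-methoxypropan-1-one, to a dienone ketalized at C6. The C2 hydroxyl would add to C8a, and loss of methanol would rearomatize to A7, (2R,3R)-2-[2,5-bis(benzyloxy)-4-methoxyphenyl]-7-hydroxy-3,5,6-trimethoxy-2,3-dihydro-4H-chromen-4-one.
- Merits: ring A comes from an aromatic starting material, and only the unchelated C7 phenol remains to be methylated, which is easier than the double methylation of 19.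
- Weak points: dienones of this kind dimerize and add methanol in competition with the hindered secondary alcohol. The oxidant must spare the hydroquinone diether and the benzylic carbinol. A6 is an open-chain beta-hydroxy aryl ketone that can lose water to an achiral chalcone or cleave by retro-aldol reaction, and its synthesis needs an aryl-metal addition with one more phenol protecting group.
- Comparison: the length is similar and the end game is better. The chosen plan never carries an open-chain beta-hydroxy aryl ketone and uses no oxidant once ring B is in place.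

Key step: step 10

Assumption: in step 4 the (4S)-auxiliary is taken to direct the aldehyde to the enolate face that gives (2R,3R) (attack anti to the benzyl group, open transition state); if the sense proved opposite, the (4R)-auxiliary would be used with no other change.

Step 1
Reactants: 1 2-methoxybenzene-1,4-diol (methoxyhydroquinone)
Product: 2 1,4-bis(benzyloxy)-2-methoxybenzene
Conditions: BnBr, K2CO3, DMF, 60 °C, argon
Reagents that add atoms: benzyl bromide, BrCc1ccccc1
Why: Williamson ether synthesis; both phenoxides are benzylated, and working under argon keeps the hydroquinone from being oxidized before it is capped.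

Step 2
Reactants: 2 1,4-bis(benzyloxy)-2-methoxybenzene
Product: 4 2,5-bis(benzyloxy)-4-methoxybenzaldehyde, via iminium salt 3 (not isolated)
Conditions: POCl3, DMF, 0 to 60 °C; then aq. NaOAc
Reagents that add atoms: N,N-dimethylformamide, CN(C)C=O (formyl carbon); water, O (carbonyl oxygen)
Why: Vilsmeier–Haack formylation; the chloroiminium ion attacks the position para to the methoxy group and ortho to a benzyloxy group, which is the most activated and is not flanked by two alkoxy groups. Aryl benzyl ethers are stable to POCl3, and iminium salt 3 is hydrolysed on work-up.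

Step 3
Reactants: 5 (4S)-4-benzyl-1,3-oxazolidine-2-thione; 6 methoxyacetyl chloride
Product: 7 (4S)-4-benzyl-3-(methoxyacetyl)-1,3-oxazolidine-2-thione
Conditions: Et3N, CH2Cl2, 0 °C to rt
Reagents that add atoms: none
Why: N-acylation of the oxazolidinethione with an acid chloride; the N-acyl imide is the thermodynamic product, and the thiocarbonyl makes it an activated amide for steps 4 and 5.

Step 4
Reactants: 7 (4S)-4-benzyl-3-(methoxyacetyl)-1,3-oxazolidine-2-thione; 4 2,5-bis(benzyloxy)-4-methoxybenzaldehyde
Product: 8 (4S)-4-benzyl-3-[(2R,3R)-3-[2,5-bis(benzyloxy)-4-methoxyphenyl]-3-hydroxy-2-methoxypropanoyl]-1,3-oxazolidine-2-thione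
Conditions: TiCl4 (1.1 equiv), i-Pr2NEt, CH2Cl2, -78 °C; then 4 pre-complexed with TiCl4 (2 equiv), -78 °C; aq. NH4Cl at -78 °C
Reagents that add atoms: none
Why: Titanium-mediated anti-selective glycolate aldol addition; soft enolization gives the Z trichlorotitanium enolate, and addition to the aldehyde pre-complexed with further TiCl4 runs through an open transition state that gives the 2,3-anti adduct. The benzyl group of the (4S)-auxiliary shields one enolate face and sets C3 as R, and the anti topology then sets C2 as R. The cold quench keeps the electron-rich benzylic alkoxide from ionizing under Lewis acid.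

Step 5
Reactants: 8 (4S)-4-benzyl-3-[(2R,3R)-3-[2,5-bis(benzyloxy)-4-methoxyphenyl]-3-hydroxy-2-methoxypropanoyl]-1,3-oxazolidine-2-thione
Product: 9 (2R,3R)-3-[2,5-bis(benzyloxy)-4-methoxyphenyl]-3-hydroxy-N,2-dimethoxy-N-methylpropanamide
Conditions: MeNHOMe·HCl, imidazole, CH2Cl2, rt
Reagents that add atoms: N,O-dimethylhydroxylamine hydrochloride, CNOC.Cl
Why: Aminolysis of the thione-activated imide to the Weinreb amide; it should proceed at room temperature under buffered conditions that touch neither the free hydroxyl nor C3, and auxiliary 5 is recovered.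

Step 6
Reactants: 9 (2R,3R)-3-[2,5-bis(benzyloxy)-4-methoxyphenyl]-3-hydroxy-N,2-dimethoxy-N-methylpropanamide; 10 prop-2-en-1-yl 3-oxobutanoate (allyl acetoacetate)
Product: 12 prop-2-en-1-yl 2-[(2R,3R)-2-[2,5-bis(benzyloxy)-4-methoxyphenyl]-3-methoxy-4-oxo-3,4-dihydro-2H-pyran-6-yl]acetate, via hydroxy diketo ester 11 (not isolated)
Conditions: 10 (3.5 equiv), NaH, THF, 0 °C; n-BuLi, -20 °C; then 9, -78 to 0 °C; aq. NH4Cl; then PPTS, CH2Cl2, 4 Å MS, rt
Reagents that add atoms: none
Why: Weinreb ketone synthesis with the 1,3-dianion of a beta-keto ester, which reacts at its terminal carbon and forms C4–C4a; one further equivalent is consumed by the hydroxyl. In 11 the C2 hydroxyl adds to the C8a ketone (6-exo-trig hemiketal) and PPTS dehydrates the hemiketal to the vinylogous ester, which forms O1–C8a. A weak acid is chosen because a strong one would ionize the benzylic C2–O bond; C2 and C3 take no part.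

Step 7
Reactants: 12 prop-2-en-1-yl 2-[(2R,3R)-2-[2,5-bis(benzyloxy)-4-methoxyphenyl]-3-methoxy-4-oxo-3,4-dihydro-2H-pyran-6-yl]acetate
Product: 13 2-[(2R,3R)-2-[2,5-bis(benzyloxy)-4-methoxyphenyl]-3-methoxy-4-oxo-3,4-dihydro-2H-pyran-6-yl]acetic acid
Conditions: Pd(PPh3)4 (cat.), sodium p-toluenesulfinate (TolSO2Na), THF/MeOH, rt; then cold dilute HCl to pH 4
Reagents that add atoms: none
Why: Tsuji–Trost deallylation; zerovalent palladium ionizes the allyl ester and the sulfinate captures the allyl group, so the acid is released without hydroxide (which could open ring C through the C3 enolate) and without strong acid. Acid 13 is used at once because a vinylogous beta-keto acid can decarboxylate on warming.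

Step 8
Reactants: 14 dimethyl 2-methoxypropanedioate (dimethyl methoxymalonate)
Product: 15 potassium (2RS)-2,3-dimethoxy-3-oxopropanoate (potassium methyl methoxymalonate)
Conditions: KOH (1.0 equiv), MeOH, 0 °C to rt
Reagents that add atoms: potassium hydroxide, [K+].[OH-]
Why: Half-saponification of a malonic diester; one equivalent of KOH cleaves one ester, and the carboxylate formed deactivates the second ester toward hydroxide.

Step 9
Reactants: 13 2-[(2R,3R)-2-[2,5-bis(benzyloxy)-4-methoxyphenyl]-3-methoxy-4-oxo-3,4-dihydro-2H-pyran-6-yl]acetic acid; 15 potassium (2RS)-2,3-dimethoxy-3-oxopropanoate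
Product: 17 methyl (2RS)-4-[(2R,3R)-2-[2,5-bis(benzyloxy)-4-methoxyphenyl]-3-methoxy-4-oxo-3,4-dihydro-2H-pyran-6-yl]-2-methoxy-3-oxobutanoate, via acyl imidazolide 16 (not isolated)
Conditions: CDI, THF, rt; then 15, MgCl2, THF/MeCN, rt to 40 °C; aq. citric acid
Reagents that add atoms: 1,1'-carbonyldiimidazole, O=C(n1ccnc1)n1ccnc1 (its imidazole stays only in intermediate 16)
Why: Decarboxylative Claisen condensation of an acyl imidazolide with a malonate half-ester; MgCl2 and the imidazole set free generate the chelated magnesium enolate of 15, which is C-acylated by 16 and loses CO2, so C6–C7 forms under nearly neutral conditions. This polarity avoids a strongly basic C8 carbanion, which would only deprotonate a methoxymalonate and would endanger C3.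

Step 10
Reactants: 17 methyl (2RS)-4-[(2R,3R)-2-[2,5-bis(benzyloxy)-4-methoxyphenyl]-3-methoxy-4-oxo-3,4-dihydro-2H-pyran-6-yl]-2-methoxy-3-oxobutanoate
Product: 19 (2R,3R)-2-[2,5-bis(benzyloxy)-4-methoxyphenyl]-5,7-dihydroxy-3,6-dimethoxy-2,3-dihydro-4H-chromen-4-one, via cyclohexenetrione 18 (not isolated)
Conditions: Mg(OMe)2 (5 equiv), MeOH/THF, rt to 50 °C; then cold dilute HCl to pH 4
Reagents that add atoms: none
Why: Proposed new method: Mg(OMe)2 deprotonates 17 at C8, which lies between the C7 ketone and the C8a=C4a vinylogous ester, and the extended enolate carries negative charge on C4a; C4a adds to the ester carbon C5, methoxide leaves, and the resulting trione 18 enolizes to the 5,7-dihydroxy-6-methoxy arene 19, which makes the sequence irreversible. The closest known reaction type is the magnesium-alkoxide-mediated Claisen cyclization of 3,5,7-triketo esters and of pyrone-masked polyketides to acylphloroglucinols; new here is that the nucleophile is the alpha carbon of a 2,3-dihydro-4H-pyran-4-one. Ring A closes in a 6-exo-trig mode through an enolate whose C4=C4a bond is exocyclic to the new ring. No stereocentre is created: the unassigned centre at C6 of 17 disappears on aromatization, and C2 and C3 are carried through. The step needs C-acylation at C4a over the other closures, and the substrate secures it: attack of the more acidic C6 on the C4 carbonyl would put the C4a=C8a double bond at a bridgehead, O-acylation would need a four- or eight-membered ring, and with O1 already on C8a only the 5,6,7-pattern can form. Ring opening by beta-elimination of O1 needs deprotonation at C3, which is disfavoured while the C4 carbonyl is part of the enolate and, in the product, of the chelate with the C5 phenoxide.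

Step 11
Reactants: 19 (2R,3R)-2-[2,5-bis(benzyloxy)-4-methoxyphenyl]-5,7-dihydroxy-3,6-dimethoxy-2,3-dihydro-4H-chromen-4-one
Product: 20 (2R,3R)-2-[2,5-bis(benzyloxy)-4-methoxyphenyl]-3,5,6,7-tetramethoxy-2,3-dihydro-4H-chromen-4-one
Conditions: MeI (excess), Ag2O, DMF, rt, dark
Reagents that add atoms: iodomethane, CI
Why: Purdie methylation; Ag2O assists O-alkylation of both phenols by MeI, the chelated C5 hydroxyl included, in a medium too weakly basic to deprotonate C3 and open ring C.

Step 12
Reactants: 20 (2R,3R)-2-[2,5-bis(benzyloxy)-4-methoxyphenyl]-3,5,6,7-tetramethoxy-2,3-dihydro-4H-chromen-4-one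
Product: 21 (2R,3R)-2-(2,5-dihydroxy-4-methoxyphenyl)-3,5,6,7-tetramethoxy-2,3-dihydro-4H-chromen-4-one
Conditions: H2 (1 atm), 10% Pd/C, EtOAc, rt; work-up under argon
Reagents that add atoms: none
Why: Catalytic hydrogenolysis of the two aryl benzyl ethers under neutral conditions, which should be faster than reduction of the aryl ketone or cleavage of the C2–O1 bond; the hydroquinone is isolated under argon.

## Compound list

1 | 2-methoxybenzene-1,4-diol (methoxyhydroquinone) | COc1cc(O)ccc1O | starting material
2 | 1,4-bis(benzyloxy)-2-methoxybenzene | COc1cc(OCc2ccccc2)ccc1OCc1ccccc1 | intermediate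
3 | N-[2,5-bis(benzyloxy)-4-methoxybenzylidene]-N-methylmethanaminium dichlorophosphate | COc1cc(OCc2ccccc2)c(C=[N+](C)C)cc1OCc1ccccc1.[O-]P(=O)(Cl)Cl | intermediate (not isolated)
4 | 2,5-bis(benzyloxy)-4-methoxybenzaldehyde | COc1cc(OCc2ccccc2)c(C=O)cc1OCc1ccccc1 | intermediate
5 | (4S)-4-benzyl-1,3-oxazolidine-2-thione | S=C1N[C@@H](Cc2ccccc2)CO1 | starting material (auxiliary)
6 | methoxyacetyl chloride | COCC(Cl)=O | starting material
7 | (4S)-4-benzyl-3-(methoxyacetyl)-1,3-oxazolidine-2-thione | COCC(=O)N1[C@@H](Cc2ccccc2)COC1=S | intermediate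
8 | (4S)-4-benzyl-3-[(2R,3R)-3-[2,5-bis(benzyloxy)-4-methoxyphenyl]-3-hydroxy-2-methoxypropanoyl]-1,3-oxazolidine-2-thione | COc1cc(OCc2ccccc2)c([C@@H](O)[C@@H](OC)C(=O)N2[C@@H](Cc3ccccc3)COC2=S)cc1OCc1ccccc1 | intermediate
9 | (2R,3R)-3-[2,5-bis(benzyloxy)-4-methoxyphenyl]-3-hydroxy-N,2-dimethoxy-N-methylpropanamide | COc1cc(OCc2ccccc2)c([C@@H](O)[C@@H](OC)C(=O)N(C)OC)cc1OCc1ccccc1 | intermediate
10 | prop-2-en-1-yl 3-oxobutanoate (allyl acetoacetate) | CC(=O)CC(=O)OCC=C | starting material
11 | prop-2-en-1-yl (6R,7R)-7-[2,5-bis(benzyloxy)-4-methoxyphenyl]-7-hydroxy-6-methoxy-3,5-dioxoheptanoate | COc1cc(OCc2ccccc2)c([C@@H](O)[C@@H](OC)C(=O)CC(=O)CC(=O)OCC=C)cc1OCc1ccccc1 | intermediate (not isolated)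
12 | prop-2-en-1-yl 2-[(2R,3R)-2-[2,5-bis(benzyloxy)-4-methoxyphenyl]-3-methoxy-4-oxo-3,4-dihydro-2H-pyran-6-yl]acetate | COc1cc(OCc4ccccc4)c([C@H]2OC(CC(=O)OCC=C)=CC(=O)[C@@H]2OC)cc1OCc5ccccc5 | intermediate
13 | 2-[(2R,3R)-2-[2,5-bis(benzyloxy)-4-methoxyphenyl]-3-methoxy-4-oxo-3,4-dihydro-2H-pyran-6-yl]acetic acid | COc1cc(OCc4ccccc4)c([C@H]2OC(CC(=O)O)=CC(=O)[C@@H]2OC)cc1OCc5ccccc5 | intermediate
14 | dimethyl 2-methoxypropanedioate (dimethyl methoxymalonate) | COC(C(=O)OC)C(=O)OC | starting material
15 | potassium (2RS)-2,3-dimethoxy-3-oxopropanoate | COC(C(=O)[O-])C(=O)OC.[K+] | intermediate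
16 | 1-{2-[(2R,3R)-2-[2,5-bis(benzyloxy)-4-methoxyphenyl]-3-methoxy-4-oxo-3,4-dihydro-2H-pyran-6-yl]acetyl}-1H-imidazole | COc1cc(OCc4ccccc4)c([C@H]2OC(CC(=O)n3ccnc3)=CC(=O)[C@@H]2OC)cc1OCc5ccccc5 | intermediate (not isolated)
17 | methyl (2RS)-4-[(2R,3R)-2-[2,5-bis(benzyloxy)-4-methoxyphenyl]-3-methoxy-4-oxo-3,4-dihydro-2H-pyran-6-yl]-2-methoxy-3-oxobutanoate | COc1cc(OCc4ccccc4)c([C@H]2OC(CC(=O)C(OC)C(=O)OC)=CC(=O)[C@@H]2OC)cc1OCc5ccccc5 | intermediate (key-step precursor)
18 | (2R,3R,6RS)-2-[2,5-bis(benzyloxy)-4-methoxyphenyl]-3,6-dimethoxy-2,3-dihydro-4H-chromene-4,5,7(6H,8H)-trione | COc1cc(OCc4ccccc4)c([C@H]2OC3=C(C(=O)C(OC)C(=O)C3)C(=O)[C@@H]2OC)cc1OCc5ccccc5 | intermediate (not isolated)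
19 | (2R,3R)-2-[2,5-bis(benzyloxy)-4-methoxyphenyl]-5,7-dihydroxy-3,6-dimethoxy-2,3-dihydro-4H-chromen-4-one | COc1cc(OCc4ccccc4)c([C@H]2Oc3cc(O)c(OC)c(O)c3C(=O)[C@@H]2OC)cc1OCc5ccccc5 | intermediate (key-step product)
20 | (2R,3R)-2-[2,5-bis(benzyloxy)-4-methoxyphenyl]-3,5,6,7-tetramethoxy-2,3-dihydro-4H-chromen-4-one | COc1cc(OCc4ccccc4)c([C@H]2Oc3cc(OC)c(OC)c(OC)c3C(=O)[C@@H]2OC)cc1OCc5ccccc5 | intermediate
21 | (2R,3R)-2-(2,5-dihydroxy-4-methoxyphenyl)-3,5,6,7-tetramethoxy-2,3-dihydro-4H-chromen-4-one | COc1cc(O)c([C@H]2Oc3cc(OC)c(OC)c(OC)c3C(=O)[C@@H]2OC)cc1O | target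

## Step count and risks

Total: 12 steps, including the one-step side branches step 3 and step 8. Longest linear sequence: 10 steps (1, 2, 4, 5, 6, 7, 9, 10, 11, 12).

**Step 10 (key step, proposed new method).** The chain may rest as the unreactive chelate of the C6 enolate, or the alpha carbon of the vinylogous ester may be too weak a nucleophile, so that no C-acylation occurs. Methoxide may also open ring C, by conjugate addition at C8a or deprotonation at C3, with loss of the C2 configuration on reclosure. The fallback uses known chalcone chemistry, sets out from aldehyde 4 and returns at 20. Commercial 1-(6-hydroxy-2,3,4-trimethoxyphenyl)ethanone F1 would be protected with chloromethyl methyl ether and NaH in DMF as 1-[2,3,4-trimethoxy-6-(methoxymethoxy)phenyl]ethanone F2. Claisen–Schmidt condensation of F2 with 4 (KOH, EtOH) should give (2E)-3-[2,5-bis(benzyloxy)-4-methoxyphenyl]-1-[2,3,4-trimethoxy-6-(methoxymethoxy)phenyl]prop-2-en-1-one F3. Juliá–Colonna epoxidation (H2O2, NaOH, poly-L-leucine) should give [(2R,3S)-3-[2,5-bis(benzyloxy)-4-methoxyphenyl]oxiran-2-yl][2,3,4-trimethoxy-6-(methoxymethoxy)phenyl]methanone F4. HCl in methanol should remove the acetal and let the phenol open the epoxide at the benzylic carbon to (2R,3R)-2-[2,5-bis(benzyloxy)-4-methoxyphenyl]-3-hydroxy-5,6,7-trimethoxy-2,3-dihydro-4H-chromen-4-one F5, the retained C3 centre directing C2 to the trans arrangement. Methylation of the C3 hydroxyl of F5 with MeI and Ag2O returns to the route at 20.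

**Step 9.** The acyl imidazolide 16 has an acidic C8–H and may self-condense or eliminate to a ketene before it meets the malonate, and acid 13 may decarboxylate before activation. The fallback sets out from 13 and returns at 17. Condensation with Meldrum's acid (DCC, DMAP, CH2Cl2) would give 5-{1-hydroxy-2-[(2R,3R)-2-[2,5-bis(benzyloxy)-4-methoxyphenyl]-3-methoxy-4-oxo-3,4-dihydro-2H-pyran-6-yl]ethylidene}-2,2-dimethyl-1,3-dioxane-4,6-dione F6. Methanolysis in refluxing methanol would give methyl 4-[(2R,3R)-2-[2,5-bis(benzyloxy)-4-methoxyphenyl]-3-methoxy-4-oxo-3,4-dihydro-2H-pyran-6-yl]-3-oxobutanoate F7. Regitz diazo transfer (4-acetamidobenzenesulfonyl azide, Et3N) would give methyl 2-diazo-4-[(2R,3R)-2-[2,5-bis(benzyloxy)-4-methoxyphenyl]-3-methoxy-4-oxo-3,4-dihydro-2H-pyran-6-yl]-3-oxobutanoate F8, and O–H insertion into methanol with catalytic Rh2(OAc)4 should give 17.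

**Step 6.** The alkoxide of 9 may undergo retro-aldol cleavage under the basic dianion conditions, the diketo ester 11 may lactonize to a 4-hydroxy-2-pyranone instead of dehydrating, and acid may ionize the benzylic C2–O bond during dehydration and erode the C2 configuration. The fallback sets out from 9 and returns at 13. Excess 1-propynylmagnesium bromide (CH3C≡CMgBr, THF, 0 °C) should give (1R,2R)-1-[2,5-bis(benzyloxy)-4-methoxyphenyl]-1-hydroxy-2-methoxyhex-4-yn-3-one F9. A 6-endo-dig cyclization with catalytic Ph3PAuCl and AgOTf should give (2R,3R)-2-[2,5-bis(benzyloxy)-4-methoxyphenyl]-3-methoxy-6-methyl-2,3-dihydro-4H-pyran-4-one F10. Deprotonation of the C8 methyl group with LiN(SiMe3)2 at -78 °C and carboxylation with CO2 then gives 13.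

**Step 4.** Facial or anti/syn selectivity may be poor with this ortho-substituted, electron-rich aldehyde, and excess TiCl4 may cleave the ortho benzyl ether or ionize the benzylic alkoxide. The fallback sets out from 4 and returns at 9. A Mukaiyama aldol addition of (Z)-1-(ethylsulfanyl)-2-methoxy-1-(trimethylsilyloxy)ethene F11, promoted by Sn(OTf)2, a chiral proline-derived diamine (antipode chosen for the 2R,3R product) and Bu2Sn(OAc)2, should give S-ethyl (2R,3R)-3-[2,5-bis(benzyloxy)-4-methoxyphenyl]-3-hydroxy-2-methoxypropanethioate F12. Aminolysis with Me2AlN(OMe)Me gives 9.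

**Step 11.** Methylation of the chelated C5 phenol may stay incomplete, the electron-rich C8 position may be C-methylated, and prolonged exposure may open ring C. The fallback sets out from 19 and returns at 20. Trimethylsilyldiazomethane in toluene/methanol should methylate only the unchelated C7 phenol to (2R,3R)-2-[2,5-bis(benzyloxy)-4-methoxyphenyl]-5-hydroxy-3,6,7-trimethoxy-2,3-dihydro-4H-chromen-4-one F13. Mitsunobu etherification of the C5 phenol (MeOH, PPh3, diisopropyl azodicarboxylate) then gives 20.

## Further compounds

F1 | step 10 | 1-(6-hydroxy-2,3,4-trimethoxyphenyl)ethanone | CC(=O)c1c(O)cc(OC)c(OC)c1OC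
F2 | step 10 | 1-[2,3,4-trimethoxy-6-(methoxymethoxy)phenyl]ethanone | CC(=O)c1c(OCOC)cc(OC)c(OC)c1OC
F3 | step 10 | (2E)-3-[2,5-bis(benzyloxy)-4-methoxyphenyl]-1-[2,3,4-trimethoxy-6-(methoxymethoxy)phenyl]prop-2-en-1-one | COCOc1cc(OC)c(OC)c(OC)c1C(=O)/C=C/c1cc(OCc2ccccc2)c(OC)cc1OCc1ccccc1
F4 | step 10 | [(2R,3S)-3-[2,5-bis(benzyloxy)-4-methoxyphenyl]oxiran-2-yl][2,3,4-trimethoxy-6-(methoxymethoxy)phenyl]methanone | COCOc1cc(OC)c(OC)c(OC)c1C(=O)[C@@H]1O[C@H]1c1cc(OCc2ccccc2)c(OC)cc1OCc1ccccc1
F5 | step 10 | (2R,3R)-2-[2,5-bis(benzyloxy)-4-methoxyphenyl]-3-hydroxy-5,6,7-trimethoxy-2,3-dihydro-4H-chromen-4-one | COc1cc(OCc4ccccc4)c([C@H]2Oc3cc(OC)c(OC)c(OC)c3C(=O)[C@@H]2O)cc1OCc5ccccc5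
F6 | step 9 | 5-{1-hydroxy-2-[(2R,3R)-2-[2,5-bis(benzyloxy)-4-methoxyphenyl]-3-methoxy-4-oxo-3,4-dihydro-2H-pyran-6-yl]ethylidene}-2,2-dimethyl-1,3-dioxane-4,6-dione | COc1cc(OCc4ccccc4)c([C@H]2OC(CC(O)=C3C(=O)OC(C)(C)OC3=O)=CC(=O)[C@@H]2OC)cc1OCc5ccccc5
F7 | step 9 | methyl 4-[(2R,3R)-2-[2,5-bis(benzyloxy)-4-methoxyphenyl]-3-methoxy-4-oxo-3,4-dihydro-2H-pyran-6-yl]-3-oxobutanoate | COc1cc(OCc4ccccc4)c([C@H]2OC(CC(=O)CC(=O)OC)=CC(=O)[C@@H]2OC)cc1OCc5ccccc5
F8 | step 9 | methyl 2-diazo-4-[(2R,3R)-2-[2,5-bis(benzyloxy)-4-methoxyphenyl]-3-methoxy-4-oxo-3,4-dihydro-2H-pyran-6-yl]-3-oxobutanoate | COc1cc(OCc4ccccc4)c([C@H]2OC(CC(=O)C(=[N+]=[N-])C(=O)OC)=CC(=O)[C@@H]2OC)cc1OCc5ccccc5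
F9 | step 6 | (1R,2R)-1-[2,5-bis(benzyloxy)-4-methoxyphenyl]-1-hydroxy-2-methoxyhex-4-yn-3-one | COc1cc(OCc2ccccc2)c([C@@H](O)[C@@H](OC)C(=O)C#CC)cc1OCc1ccccc1
F10 | step 6 | (2R,3R)-2-[2,5-bis(benzyloxy)-4-methoxyphenyl]-3-methoxy-6-methyl-2,3-dihydro-4H-pyran-4-one | COc1cc(OCc4ccccc4)c([C@H]2OC(C)=CC(=O)[C@@H]2OC)cc1OCc5ccccc5
F11 | step 4 | (Z)-1-(ethylsulfanyl)-2-methoxy-1-(trimethylsilyloxy)ethene | CCS/C(O[Si](C)(C)C)=C\OC
F12 | step 4 | S-ethyl (2R,3R)-3-[2,5-bis(benzyloxy)-4-methoxyphenyl]-3-hydroxy-2-methoxypropanethioate | COc1cc(OCc2ccccc2)c([C@@H](O)[C@@H](OC)C(=O)SCC)cc1OCc1ccccc1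
F13 | step 11 | (2R,3R)-2-[2,5-bis(benzyloxy)-4-methoxyphenyl]-5-hydroxy-3,6,7-trimethoxy-2,3-dihydro-4H-chromen-4-one | COc1cc(OCc4ccccc4)c([C@H]2Oc3cc(OC)c(OC)c(O)c3C(=O)[C@@H]2OC)cc1OCc5ccccc5
A1 | alternative 1 | 1,4-bis(benzyloxy)-2-[(1S)-1-(2-ethenyl-3,4,5-trimethoxyphenoxy)prop-2-en-1-yl]-5-methoxybenzene | COc1cc(OCc4ccccc4)c([C@H](C=C)Oc3cc(OC)c(OC)c(OC)c3C=C)cc1OCc5ccccc5
A2 | alternative 1 | (S)-2-[2,5-bis(benzyloxy)-4-methoxyphenyl]-5,6,7-trimethoxy-2H-chromene | COc1cc(OCc4ccccc4)c([C@H]2Oc3cc(OC)c(OC)c(OC)c3C=C2)cc1OCc5ccccc5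
A3 | alternative 2 | 2,3,4-trimethoxy-6-(trimethylsilyl)phenyl trifluoromethanesulfonate | COc1cc([Si](C)(C)C)c(OS(=O)(=O)C(F)(F)F)c(OC)c1OC
A4 | alternative 2 | methyl (2R,3R)-3-[2,5-bis(benzyloxy)-4-methoxyphenyl]-3-hydroxy-2-methoxypropanoate | COc1cc(OCc2ccccc2)c([C@@H](O)[C@@H](OC)C(=O)OC)cc1OCc1ccccc1
A5 | alternative 2 | (2R,3R)-2-[2,5-bis(benzyloxy)-4-methoxyphenyl]-3,5,6,7-tetramethoxy-2,3-dihydro-4H-chromen-4-one | COc1cc(OCc4ccccc4)c([C@H]2Oc3cc(OC)c(OC)c(OC)c3C(=O)[C@@H]2OC)cc1OCc5ccccc5
A6 | alternative 3 | (2R,3R)-3-[2,5-bis(benzyloxy)-4-methoxyphenyl]-3-hydroxy-1-(4-hydroxy-2,3-dimethoxyphenyl)-2-methoxypropan-1-one | COc1cc(OCc2ccccc2)c([C@@H](O)[C@@H](OC)C(=O)c2ccc(O)c(OC)c2OC)cc1OCc1ccccc1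
A7 | alternative 3 | (2R,3R)-2-[2,5-bis(benzyloxy)-4-methoxyphenyl]-7-hydroxy-3,5,6-trimethoxy-2,3-dihydro-4H-chromen-4-one | COc1cc(OCc4ccccc4)c([C@H]2Oc3cc(O)c(OC)c(OC)c3C(=O)[C@@H]2OC)cc1OCc5ccccc5
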